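## Retrosynthetic overview

- The only ring, the 4-hydroxy-2-pyranone, is closed last among the skeletal events by O1–C2 lactonisation (C–O) of an open-chain 3,5-dioxo ester. Only the oxidation of the C9 carbinol to the ketone follows, because a C9 ketone would make C6–H a doubly vinylogous 1,3-dicarbonyl C–H that no base step could tolerate. (Side-chain numbering: C1–C14 of the tetradecatetraenyl chain, C2 on the pyranone.)
- The 3,5-dioxo ester comes from a 2,4-dienoate ester and the dianion of methyl 2-methyl-3-oxopentanoate.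
- C8–C9 comes from an (E)-alkenylzinc (syn-hydrozirconation of a methyl-capped alkyne) and (2E,4S)-2,4-dimethylhex-2-enal, which carries C12 from (S)-2-methylbutan-1-ol.
- The C6 stereocentre and the C5–C6 bond come from an enantioconvergent nickel coupling of racemic 4-bromopent-2-yne with an alkenylzinc made by carboalumination of prop-2-yn-1-ol.
- The four trisubstituted E-alkenes come from carboalumination, two Wittig reactions and the hydrozirconation.

The ligand enantiomer that gives (S)-10 in step 3 is to be established on the first run.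

## Route

Step 1
Reactants: 1 (S)-2-methylbutan-1-ol; 2 2-(triphenylphosphoranylidene)propanal
Product: 4 (2E,4S)-2,4-dimethylhex-2-enal, via (S)-2-methylbutanal 3 (not isolated)
Conditions: TEMPO (1 mol%), KBr (10 mol%), NaOCl (1.1 equiv), NaHCO3, CH2Cl2/H2O, 0 °C; dried CH2Cl2 layer, 2 (1.05 equiv), PhMe added, CH2Cl2 distilled off, 80 °C
Reagents that add atoms: none
Why: Buffered TEMPO/hypochlorite oxidation gives the configurationally labile aldehyde 3 cold and it is trapped at once by the stabilised, E-selective formyl ylide (Wittig reaction), so the C4 stereocentre comes unchanged from the chiral pool.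

Step 2
Reactants: 5 pent-3-yn-2-ol (racemic)
Product: 6 4-bromopent-2-yne (racemic)
Conditions: PPh3 (1.1 equiv), CBr4 (1.1 equiv), CH2Cl2, 0 °C
Reagents that add atoms: tetrabromomethane, BrC(Br)(Br)Br
Why: Appel reaction; bromide displaces the alkoxyphosphonium ion at 0 °C without allene formation, and the product is needed only as the racemate.

Step 3
Reactants: 7 prop-2-yn-1-ol; 6 4-bromopent-2-yne (racemic)
Product: 10 (2E,4S)-2,4-dimethylhept-2-en-5-yn-1-ol, via alkenylalane 8 (not isolated), via alkenylzinc chloride 9 (not isolated)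
Conditions: 7 (1.6 equiv), Me3Al (4.8 equiv), Cp2ZrCl2 (0.4 equiv), CH2Cl2, 0 °C→rt, 16 h; volatiles removed in vacuo; ZnCl2 (1.6 equiv), THF, 0 °C; then 6 (1.0 equiv), NiCl2(dme) (5 mol%), 2,6-bis(cis-3a,8a-dihydro-8H-indeno[1,2-d]oxazol-2-yl)pyridine (6.5 mol%, enantiomer giving (S)-10), DME, −20 °C, 24 h; aq. NH4Cl
Reagents that add atoms: trimethylaluminium, C[Al](C)C
Why: Proposed new method: a nickel/pybox-catalysed enantioconvergent Negishi alkenylation of a racemic secondary propargylic bromide with a trisubstituted alkenylzinc made in the same flask by Zr-catalysed syn-carboalumination (which fixes the 2E alkene and the C2 methyl); a monovalent pybox-bound alkenylnickel abstracts bromine from either enantiomer of 6 to give a planar propargyl radical, the radical is captured at its propargylic (not allenic) terminus on the face left open by the C2-symmetric ligand, and reductive elimination from trivalent nickel forms the C3–C4 bond with retention of alkene geometry and sets C4 as (S); the closest known reactions are the nickel/pybox stereoconvergent Negishi arylation of racemic propargylic bromides and the nickel-catalysed stereoconvergent alkenylation of racemic α-bromo ketones with alkenylzirconium reagents.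

Step 4
Reactants: 10 (2E,4S)-2,4-dimethylhept-2-en-5-yn-1-ol; 11 ethyl 2-(triphenylphosphoranylidene)propanoate
Product: 13 ethyl (2E,4E,6S)-2,4,6-trimethylnona-2,4-dien-7-ynoate, via enynal 12 (not isolated)
Conditions: MnO2 (15 equiv), 11 (1.3 equiv), CH2Cl2, 40 °C
Reagents that add atoms: none
Why: Tandem allylic oxidation/Wittig olefination; neutral MnO2 gives the enal, which the stabilised α-methyl ylide converts in situ into the 2E ester, so the γ-stereocentre of the sensitive enal is never exposed to base or isolation.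

Step 5
Reactants: 13 ethyl (2E,4E,6S)-2,4,6-trimethylnona-2,4-dien-7-ynoate; 4 (2E,4S)-2,4-dimethylhex-2-enal
Product: 16 ethyl (2E,4E,6S,7E,10E,12S)-9-hydroxy-2,4,6,8,10,12-hexamethyltetradeca-2,4,7,10-tetraenoate (mixture at C9), via alkenylzirconocene 14 (not isolated), via alkenyl(methyl)zinc 15 (not isolated)
Conditions: Cp2Zr(H)Cl (1.4 equiv), CH2Cl2, rt, 2 h; Me2Zn (1.4 equiv), −65 °C; 4 (1.5 equiv), 0 °C; aq. NH4Cl
Reagents that add atoms: none
Why: Hydrozirconation/zirconium-to-zinc transmetalation/carbonyl alkenylation; Cp2Zr(H)Cl adds syn across the internal alkyne with zirconium on the less hindered methyl-bearing carbon (the slight excess equilibrates the regioisomers), the ester and the trisubstituted alkenes stay inert, and the alkenylzinc adds 1,2 to enal 4 to give the 7E alkene, the new C9 carbinol being an epimer mixture that step 7 erases.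

Step 6
Reactants: 16 ethyl (2E,4E,6S,7E,10E,12S)-9-hydroxy-2,4,6,8,10,12-hexamethyltetradeca-2,4,7,10-tetraenoate; 17 methyl 2-methyl-3-oxopentanoate
Product: 20 4-hydroxy-6-[(2E,4E,6S,7E,10E,12S)-9-hydroxy-4,6,8,10,12-pentamethyltetradeca-2,4,7,10-tetraen-2-yl]-3,5-dimethyl-2H-pyran-2-one (mixture at C9), via keto ester dianion 18 (not isolated), via dioxo ester 19 (not isolated)
Conditions: 17 (3.5 equiv), LiN(iPr)2 (7.0 equiv), THF, −78→0 °C; 16, −78→−20 °C; AcOH; crude, DBU (4 equiv), PhMe, rt→40 °C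
Reagents that add atoms: none
Why: Claisen-type γ-acylation of a β-keto ester dianion by the dienoate, then DBU-mediated enol lactonisation in which the C5 enol oxygen attacks the methyl ester carbonyl (O1–C2 bond) with loss of methanol and closes the only ring, the C9 hydroxyl riding through as its alkoxide so that C6–H stays only singly activated.

Step 7
Reactants: 20 4-hydroxy-6-[(2E,4E,6S,7E,10E,12S)-9-hydroxy-4,6,8,10,12-pentamethyltetradeca-2,4,7,10-tetraen-2-yl]-3,5-dimethyl-2H-pyran-2-one
Product: 21 4-hydroxy-3,5-dimethyl-6-[(2E,4E,6S,7E,10E,12S)-4,6,8,10,12-pentamethyl-9-oxotetradeca-2,4,7,10-tetraen-2-yl]-2H-pyran-2-one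
Conditions: MnO2 (20 equiv), CH2Cl2, rt
Reagents that add atoms: none
Why: Allylic oxidation with MnO2 converts the doubly allylic C9 alcohol into the cross-conjugated dienone under neutral heterogeneous conditions, so the now base-labile C6 stereocentre and the acidic pyranone are left alone and both C9 epimers converge on the target.

## Compound list

1 | (S)-2-methylbutan-1-ol | CC[C@H](C)CO | starting material
2 | 2-(triphenylphosphoranylidene)propanal | CC(C=O)=P(c1ccccc1)(c1ccccc1)c1ccccc1 | starting material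
3 | (S)-2-methylbutanal | CC[C@H](C)C=O | intermediate
4 | (2E,4S)-2,4-dimethylhex-2-enal | CC[C@H](C)/C=C(\C)C=O | intermediate
5 | pent-3-yn-2-ol (racemic) | CC#CC(C)O | starting material
6 | 4-bromopent-2-yne (racemic) | CC#CC(C)Br | intermediate
7 | prop-2-yn-1-ol | C#CCO | starting material
8 | {(1E)-3-[(dimethylalumanyl)oxy]-2-methylprop-1-en-1-yl}dimethylalumane | C[Al](C)/C=C(\C)CO[Al](C)C | intermediate
9 | chloro{(1E)-3-[(dimethylalumanyl)oxy]-2-methylprop-1-en-1-yl}zinc | Cl[Zn]/C=C(\C)CO[Al](C)C | intermediate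
10 | (2E,4S)-2,4-dimethylhept-2-en-5-yn-1-ol | CC#C[C@@H](C)/C=C(\C)CO | intermediate
11 | ethyl 2-(triphenylphosphoranylidene)propanoate | CCOC(=O)C(C)=P(c1ccccc1)(c1ccccc1)c1ccccc1 | starting material
12 | (2E,4S)-2,4-dimethylhept-2-en-5-ynal | CC#C[C@@H](C)/C=C(\C)C=O | intermediate
13 | ethyl (2E,4E,6S)-2,4,6-trimethylnona-2,4-dien-7-ynoate | CC#C[C@@H](C)/C=C(C)/C=C(\C)C(=O)OCC | intermediate
14 | ethyl (2E,4E,6S,7E)-8-[chlorobis(cyclopentadienyl)zirconio]-2,4,6-trimethylnona-2,4,7-trienoate | Cl[Zr](C1C=CC=C1)(C1C=CC=C1)/C(C)=C/[C@@H](C)/C=C(C)/C=C(\C)C(=O)OCC | intermediate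
15 | ethyl (2E,4E,6S,7E)-2,4,6-trimethyl-8-(methylzincio)nona-2,4,7-trienoate | C[Zn]/C(C)=C/[C@@H](C)/C=C(C)/C=C(\C)C(=O)OCC | intermediate
16 | ethyl (2E,4E,6S,7E,10E,12S)-9-hydroxy-2,4,6,8,10,12-hexamethyltetradeca-2,4,7,10-tetraenoate (mixture at C9) | CC[C@H](C)/C=C(\C)C(O)/C(C)=C/[C@@H](C)/C=C(C)/C=C(\C)C(=O)OCC | intermediate
17 | methyl 2-methyl-3-oxopentanoate | CCC(=O)C(C)C(=O)OC | starting material
18 | dilithium 1-methoxy-2-methylpenta-1,3-diene-1,3-bis(olate) | CC=C([O-])C(C)=C([O-])OC.[Li+].[Li+] | intermediate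
19 | methyl (6E,8E,10S,11E,14E,16S)-13-hydroxy-2,4,6,8,10,12,14,16-octamethyl-3,5-dioxooctadeca-6,8,11,14-tetraenoate | CC[C@H](C)/C=C(\C)C(O)/C(C)=C/[C@@H](C)/C=C(C)/C=C(\C)C(=O)C(C)C(=O)C(C)C(=O)OC | intermediate
20 | 4-hydroxy-6-[(2E,4E,6S,7E,10E,12S)-9-hydroxy-4,6,8,10,12-pentamethyltetradeca-2,4,7,10-tetraen-2-yl]-3,5-dimethyl-2H-pyran-2-one (mixture at C9) | CC[C@H](C)/C=C(\C)C(O)/C(C)=C/[C@@H](C)/C=C(C)/C=C(\C)c1oc(=O)c(C)c(O)c1C | intermediate
21 | 4-hydroxy-3,5-dimethyl-6-[(2E,4E,6S,7E,10E,12S)-4,6,8,10,12-pentamethyl-9-oxotetradeca-2,4,7,10-tetraen-2-yl]-2H-pyran-2-one | CC[C@H](C)/C=C(\C)C(=O)/C(C)=C/[C@@H](C)/C=C(C)/C=C(\C)c1oc(=O)c(C)c(O)c1C | target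

## Step count and risks

Total step count: 7. Longest linear sequence: 6 steps (5 → 6 → 10 → 13 → 16 → 20 → 21).

**Step 3 (the proposed new coupling).** The risks are a low ee with a propargylic radical that carries only methyl groups, competing methyl transfer from residual Al–Me/Zn–Me species, and interference by the aluminium alkoxide. Any (R)-10 would appear after step 5 as a C6 epimer. The fallback uses known chemistry, sets out from 5 and comes back at 10. Lipase-mediated kinetic resolution of 5 (Amano lipase PS, vinyl acetate, run past 50% conversion) leaves (S)-pent-3-yn-2-ol F1. MsCl/Et3N gives (S)-pent-3-yn-2-yl methanesulfonate F2. A Marshall propargylation with methacrolein (Pd(OAc)2 5 mol%, PPh3, InI (indium monoiodide), THF/DMPU, rt) goes by anti SN2' attack of zerovalent palladium, transmetalation to the allenylindium and syn SE2' addition through a cyclic transition state. It transfers the chirality with net inversion and gives the anti adduct (3R,4R)-2,4-dimethylhept-1-en-5-yn-3-ol F3. A Ph3SiOReO3-catalysed 1,3-transposition of this allylic alcohol (chair-like [3,3] shift, Et2O, 0 °C) moves the hydroxyl to the primary position and forms the trisubstituted E alkene, which is 10.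

**Step 5.** The risks are incomplete regiocontrol of the hydrozirconation, slow reduction of the dienoate by Cp2Zr(H)Cl during the longer reaction time an internal alkyne needs, and sluggish addition of a hindered alkenylzinc to a hindered enal. The fallback sets out from 10 and comes back at 16. Hydrozirconation of 10 itself (Cp2Zr(H)Cl 2.3 equiv, the first equivalent consumed by the hydroxyl, no ester present) and iodinolysis with I2 give (2E,4S,5E)-6-iodo-2,4-dimethylhepta-2,5-dien-1-ol F4. The tandem MnO2/Wittig reaction with 11 gives ethyl (2E,4E,6S,7E)-8-iodo-2,4,6-trimethylnona-2,4,7-trienoate F5. A Nozaki–Hiyama–Kishi coupling of F5 with enal 4 (CrCl2 6 equiv, NiCl2 1 mol%, DMSO, rt) then gives 16.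

**Step 6.** The risks are proton transfer from C6–H or the C4 methyl of the dienoate to the dianion in place of acylation, and base-induced isomerisation of the skipped diene during the DBU stage. The fallback sets out from 16 and comes back at 20; it replaces the ester acylation by an aldehyde aldol, which is fast at −78 °C. TBSOTf/2,6-lutidine gives 9-silyloxy ester F6. iBu2AlH gives 9-silyloxy tetraenol F7. MnO2 gives 9-silyloxy tetraenal F8. Addition of dianion 18 at −78 °C gives aldol adduct F9. Dess–Martin periodinane gives silylated dioxo ester F10. DBU in PhMe closes the ring by the same O1–C2 lactonisation to silylated pyranone F11. Bu4NF buffered with AcOH then releases 20.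

## Further compounds

F1 | step 3 | (S)-pent-3-yn-2-ol | CC#C[C@H](C)O
F2 | step 3 | (S)-pent-3-yn-2-yl methanesulfonate | CC#C[C@H](C)OS(C)(=O)=O
F3 | step 3 | (3R,4R)-2,4-dimethylhept-1-en-5-yn-3-ol | C=C(C)[C@H](O)[C@H](C)C#CC
F4 | step 5 | (2E,4S,5E)-6-iodo-2,4-dimethylhepta-2,5-dien-1-ol | I/C(C)=C/[C@@H](C)/C=C(\C)CO
F5 | step 5 | ethyl (2E,4E,6S,7E)-8-iodo-2,4,6-trimethylnona-2,4,7-trienoate | I/C(C)=C/[C@@H](C)/C=C(C)/C=C(\C)C(=O)OCC
F6 | step 6 | ethyl (2E,4E,6S,7E,10E,12S)-9-[(tert-butyldimethylsilyl)oxy]-2,4,6,8,10,12-hexamethyltetradeca-2,4,7,10-tetraenoate | CC[C@H](C)/C=C(\C)C(O[Si](C)(C)C(C)(C)C)/C(C)=C/[C@@H](C)/C=C(C)/C=C(\C)C(=O)OCC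
F7 | step 6 | (2E,4E,6S,7E,10E,12S)-9-[(tert-butyldimethylsilyl)oxy]-2,4,6,8,10,12-hexamethyltetradeca-2,4,7,10-tetraen-1-ol | CC[C@H](C)/C=C(\C)C(O[Si](C)(C)C(C)(C)C)/C(C)=C/[C@@H](C)/C=C(C)/C=C(\C)CO
F8 | step 6 | (2E,4E,6S,7E,10E,12S)-9-[(tert-butyldimethylsilyl)oxy]-2,4,6,8,10,12-hexamethyltetradeca-2,4,7,10-tetraenal | CC[C@H](C)/C=C(\C)C(O[Si](C)(C)C(C)(C)C)/C(C)=C/[C@@H](C)/C=C(C)/C=C(\C)C=O
F9 | step 6 | methyl (6E,8E,10S,11E,14E,16S)-13-[(tert-butyldimethylsilyl)oxy]-5-hydroxy-2,4,6,8,10,12,14,16-octamethyl-3-oxooctadeca-6,8,11,14-tetraenoate | CC[C@H](C)/C=C(\C)C(O[Si](C)(C)C(C)(C)C)/C(C)=C/[C@@H](C)/C=C(C)/C=C(\C)C(O)C(C)C(=O)C(C)C(=O)OC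
F10 | step 6 | methyl (6E,8E,10S,11E,14E,16S)-13-[(tert-butyldimethylsilyl)oxy]-2,4,6,8,10,12,14,16-octamethyl-3,5-dioxooctadeca-6,8,11,14-tetraenoate | CC[C@H](C)/C=C(\C)C(O[Si](C)(C)C(C)(C)C)/C(C)=C/[C@@H](C)/C=C(C)/C=C(\C)C(=O)C(C)C(=O)C(C)C(=O)OC
F11 | step 6 | 6-[(2E,4E,6S,7E,10E,12S)-9-[(tert-butyldimethylsilyl)oxy]-4,6,8,10,12-pentamethyltetradeca-2,4,7,10-tetraen-2-yl]-4-hydroxy-3,5-dimethyl-2H-pyran-2-one | CC[C@H](C)/C=C(\C)C(O[Si](C)(C)C(C)(C)C)/C(C)=C/[C@@H](C)/C=C(C)/C=C(\C)c1oc(=O)c(C)c(O)c1C
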